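**Plan**
Retrosynthesis: the three MOM ethers come off last; the pyran ring C of the (2S)-flavan is then cut at C4–C4a and at O1–C8a together, giving a ring A aryl iodide (iodine on C8a) and a ring B (S)-1-aryl-3-iodopropan-1-ol (C2–C3–C4 with O1 on C2).
Enabling feature: C8a sits between C8, blocked by its prenyl group, and C4a, the only free ortho C–H of ring A; this is the pattern a Catellani palladium/norbornene relay needs to alkylate C4a with C4 and then close O1 onto C8a.
Forward: rings A and B are bought as bromoarenes and each is prenylated by directed ortho-lithiation between OMOM and Br; ring B is then acylated and reduced; ring C is the only ring made, in the convergent step 9.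
Stereochemistry: the single stereocentre C2 is set as S by CBS reduction of a β-chloro ketone (step 7), and no bond to it is made or broken afterwards.

Key step: step 9

Assumption: 5-bromo-2-methoxyphenol, 4-bromobenzene-1,2-diol, prenyl bromide and 3-chloro-N-methoxy-N-methylpropanamide are taken as catalogue chemicals; LiN(iPr)2 is used as a commercial solution.

Step 1
Reactants: 1 5-bromo-2-methoxyphenol
Product: 2 4-bromo-1-methoxy-2-(methoxymethoxy)benzene
Conditions: MOMCl (1.3 equiv), K2CO3 (2 equiv), acetone, 0 °C to rt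
Reagents that add atoms: chloromethyl methyl ether (MOMCl), COCCl
Why: Williamson-type O-alkylation of the phenoxide by the α-chloro ether should give the MOM acetal, which is inert to the lithium bases used next and serves as the ortho-directing group in step 2.

Step 2
Reactants: 2 4-bromo-1-methoxy-2-(methoxymethoxy)benzene; 3 1-bromo-3-methylbut-2-ene (prenyl bromide)
Product: 6 1-bromo-4-methoxy-3-(methoxymethoxy)-2-(3-methylbut-2-en-1-yl)benzene, via aryllithium 4 (not isolated), via arylcopper 5 (not isolated)
Conditions: LiN(iPr)2 (1.1 equiv), THF, −78 °C; CuBr·SMe2 (1.1 equiv), −78 to −40 °C; 3 (1.3 equiv), −40 to 0 °C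
Reagents that add atoms: none
Why: Directed ortho-metalation: the C–H between OMOM (coordination) and Br (inductive acidification) is the most acidic one, the amide base leaves the C–Br bond alone, transmetalation to monovalent copper holds back loss of LiBr to an aryne, and the arylcopper should couple with the allylic bromide at its unhindered primary carbon (SN2 allylation).

Step 3
Reactants: 6 1-bromo-4-methoxy-3-(methoxymethoxy)-2-(3-methylbut-2-en-1-yl)benzene
Product: 7 1-iodo-4-methoxy-3-(methoxymethoxy)-2-(3-methylbut-2-en-1-yl)benzene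
Conditions: NaI (2 equiv), CuI (10 mol%), trans-N,N'-dimethylcyclohexane-1,2-diamine (20 mol%), 1,4-dioxane, 110 °C
Reagents that add atoms: sodium iodide (NaI), [Na+].[I-]
Why: Copper-catalysed aromatic Finkelstein exchange, driven by the poor solubility of NaBr in dioxane, should give the aryl iodide that step 9 needs for fast oxidative addition while the acetal and the olefin stay untouched.

Step 4
Reactants: 8 4-bromobenzene-1,2-diol
Product: 9 4-bromo-1,2-bis(methoxymethoxy)benzene
Conditions: MOMCl (2.6 equiv), K2CO3 (4 equiv), acetone, 0 °C to rt, argon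
Reagents that add atoms: chloromethyl methyl ether (MOMCl), COCCl
Why: Double Williamson-type O-alkylation of the catechol should give the bis-MOM ether, in which the C2 acetal and the C4 bromine together flank and acidify C3–H for step 5.

Step 5
Reactants: 9 4-bromo-1,2-bis(methoxymethoxy)benzene; 3 1-bromo-3-methylbut-2-ene (prenyl bromide)
Product: 12 1-bromo-3,4-bis(methoxymethoxy)-2-(3-methylbut-2-en-1-yl)benzene, via aryllithium 10 (not isolated), via arylcopper 11 (not isolated)
Conditions: LiN(iPr)2 (1.1 equiv), THF, −78 °C; CuBr·SMe2 (1.1 equiv), −78 to −40 °C; 3 (1.3 equiv), −40 to 0 °C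
Reagents that add atoms: none
Why: Directed ortho-metalation as in step 2: deprotonation should occur at the C–H flanked by OMOM and Br, and the derived arylcopper should be allylated at the primary carbon of prenyl bromide.

Step 6
Reactants: 12 1-bromo-3,4-bis(methoxymethoxy)-2-(3-methylbut-2-en-1-yl)benzene; 13 3-chloro-N-methoxy-N-methylpropanamide
Product: 16 1-[3,4-bis(methoxymethoxy)-2-(3-methylbut-2-en-1-yl)phenyl]-3-chloropropan-1-one, via aryllithium 14 (not isolated), via lithium hemiaminal alkoxide 15 (not isolated)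
Conditions: n-BuLi (1.05 equiv), THF, −78 °C; 13 (1.2 equiv), −78 °C; aq NH4Cl at −78 °C
Reagents that add atoms: none
Why: Bromine–lithium exchange is faster than any deprotonation at −78 °C and the Weinreb ketone synthesis stops at the chelated tetrahedral adduct 15, so no second addition occurs and the cold quench should release the β-chloro ketone before HCl can be eliminated.

Step 7
Reactants: 16 1-[3,4-bis(methoxymethoxy)-2-(3-methylbut-2-en-1-yl)phenyl]-3-chloropropan-1-one
Product: 18 (1S)-1-[3,4-bis(methoxymethoxy)-2-(3-methylbut-2-en-1-yl)phenyl]-3-chloropropan-1-ol, via catechol borate ester 17 (not isolated)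
Conditions: (R)-2-methyl-CBS-oxazaborolidine (15 mol%), catecholborane (1.5 equiv), toluene, −78 to −40 °C; then H2O work-up
Reagents that add atoms: none
Why: CBS reduction: the (R)-oxazaborolidine binds the ketone with the large ortho-substituted aryl group away from the catalyst and delivers hydride from catecholborane to the Re face, which should set C2 as S, while catecholborane does not hydroborate the prenyl olefins at low temperature.

Step 8
Reactants: 18 (1S)-1-[3,4-bis(methoxymethoxy)-2-(3-methylbut-2-en-1-yl)phenyl]-3-chloropropan-1-ol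
Product: 19 (1S)-1-[3,4-bis(methoxymethoxy)-2-(3-methylbut-2-en-1-yl)phenyl]-3-iodopropan-1-ol
Conditions: NaI (3 equiv), acetone, reflux, dark
Reagents that add atoms: sodium iodide (NaI), [Na+].[I-]
Why: Finkelstein exchange (SN2 at the primary carbon, driven by precipitation of NaCl) should give the more reactive alkyl iodide without touching the carbinol stereocentre.

Step 9
Reactants: 7 1-iodo-4-methoxy-3-(methoxymethoxy)-2-(3-methylbut-2-en-1-yl)benzene; 19 (1S)-1-[3,4-bis(methoxymethoxy)-2-(3-methylbut-2-en-1-yl)phenyl]-3-iodopropan-1-ol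
Product: 21 (2S)-2-[3,4-bis(methoxymethoxy)-2-(3-methylbut-2-en-1-yl)phenyl]-6-methoxy-7-(methoxymethoxy)-8-(3-methylbut-2-en-1-yl)-3,4-dihydro-2H-chromene, via arylpalladium iodide 20 (not isolated)
Conditions: Pd(OAc)2 (10 mol%), RuPhos (2-dicyclohexylphosphino-2',6'-diisopropoxybiphenyl, 20 mol%), norbornene (2 equiv), Cs2CO3 (3 equiv), 19 (1.5 equiv), 1,4-dioxane, 100 °C, argon
Reagents that add atoms: none
Why: Proposed new method: oxidative addition of the C–I bond of 7 to zerovalent palladium, syn-exo carbopalladation of norbornene and carbonate-assisted palladation of the only free ortho C–H (the future C4a) should give an aryl–norbornyl palladacycle of divalent palladium, which adds the primary C–I bond of 19 to reach tetravalent palladium; C(sp2)–C(sp3) reductive elimination then forms C4–C4a and the now 2,6-disubstituted aryl expels norbornene by β-carbon elimination to give 20. The caesium alkoxide of the tethered carbinol then replaces iodide on palladium and C–O reductive elimination forms O1–C8a, so that ring C closes by contraction of a seven-membered aryl(alkoxo)palladacycle to the six-membered pyran (an intramolecular Buchwald–Hartwig etherification) and zerovalent palladium is returned. The closest known reaction types are the Catellani ortho-alkylation/ipso-amination annulation of aryl iodides with bromoalkylamines to tetrahydroquinolines, the palladium/norbornene annulation of aryl iodides with epoxides to 2,3-dihydrobenzofurans and the palladium-catalysed cyclisation of 3-(2-haloaryl)propyl secondary carbinols to chromans without loss of configuration; the use of a γ-iodo alcohol to build a chroman in this relay is the untested part. No stereocentre is created: C2 is the carbinol carbon of 19, none of its bonds is made or broken, and the S configuration from step 7 should be retained as long as β-hydride elimination from the palladium alkoxide stays slower than C–O reductive elimination, which the bulky electron-rich phosphine RuPhos is chosen to ensure. The step needs a single ortho-alkylation at one defined site, and the C8 prenyl group secures it by blocking the second ortho position and by forcing norbornene extrusion once C4a is substituted (ortho effect). It also needs chemoselectivity for strained norbornene over the two prenyl olefins, which as trisubstituted alkenes are poor partners for carbopalladation and cannot reach the aryl–palladium bond in a favourable ring size.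

Step 10
Reactants: 21 (2S)-2-[3,4-bis(methoxymethoxy)-2-(3-methylbut-2-en-1-yl)phenyl]-6-methoxy-7-(methoxymethoxy)-8-(3-methylbut-2-en-1-yl)-3,4-dihydro-2H-chromene
Product: 22 (2S)-2-[3,4-dihydroxy-2-(3-methylbut-2-en-1-yl)phenyl]-6-methoxy-8-(3-methylbut-2-en-1-yl)-3,4-dihydro-2H-chromen-7-ol
Conditions: HCl (about 1 M) in MeOH, 0 °C to rt, argon
Reagents that add atoms: none
Why: Acid-catalysed acetal solvolysis (transacetalisation to dimethoxymethane) should free the three phenols under conditions mild enough to leave the prenyl groups, the aryl methyl ether and the benzylic C2–O1 bond intact.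

**Compound list**
1 | 5-bromo-2-methoxyphenol | COc1ccc(Br)cc1O | starting material
2 | 4-bromo-1-methoxy-2-(methoxymethoxy)benzene | COc1ccc(Br)cc1OCOC | intermediate
3 | 1-bromo-3-methylbut-2-ene (prenyl bromide) | CC(C)=CCBr | starting material
4 | [6-bromo-3-methoxy-2-(methoxymethoxy)phenyl]lithium | [Li]c1c(Br)ccc(OC)c1OCOC | intermediate
5 | [6-bromo-3-methoxy-2-(methoxymethoxy)phenyl]copper (monovalent copper) | [Cu]c1c(Br)ccc(OC)c1OCOC | intermediate
6 | 1-bromo-4-methoxy-3-(methoxymethoxy)-2-(3-methylbut-2-en-1-yl)benzene | COc1ccc(Br)c(CC=C(C)C)c1OCOC | intermediate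
7 | 1-iodo-4-methoxy-3-(methoxymethoxy)-2-(3-methylbut-2-en-1-yl)benzene | COc1ccc(I)c(CC=C(C)C)c1OCOC | intermediate
8 | 4-bromobenzene-1,2-diol | Oc1ccc(Br)cc1O | starting material
9 | 4-bromo-1,2-bis(methoxymethoxy)benzene | COCOc1ccc(Br)cc1OCOC | intermediate
10 | [6-bromo-2,3-bis(methoxymethoxy)phenyl]lithium | [Li]c1c(Br)ccc(OCOC)c1OCOC | intermediate
11 | [6-bromo-2,3-bis(methoxymethoxy)phenyl]copper (monovalent copper) | [Cu]c1c(Br)ccc(OCOC)c1OCOC | intermediate
12 | 1-bromo-3,4-bis(methoxymethoxy)-2-(3-methylbut-2-en-1-yl)benzene | COCOc1ccc(Br)c(CC=C(C)C)c1OCOC | intermediate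
13 | 3-chloro-N-methoxy-N-methylpropanamide | CON(C)C(=O)CCCl | starting material
14 | [3,4-bis(methoxymethoxy)-2-(3-methylbut-2-en-1-yl)phenyl]lithium | [Li]c1ccc(OCOC)c(OCOC)c1CC=C(C)C | intermediate
15 | lithium 1-[3,4-bis(methoxymethoxy)-2-(3-methylbut-2-en-1-yl)phenyl]-3-chloro-1-[methoxy(methyl)amino]propan-1-olate | [Li+].[O-]C(CCCl)(N(C)OC)c1ccc(OCOC)c(OCOC)c1CC=C(C)C | intermediate
16 | 1-[3,4-bis(methoxymethoxy)-2-(3-methylbut-2-en-1-yl)phenyl]-3-chloropropan-1-one | O=C(CCCl)c1ccc(OCOC)c(OCOC)c1CC=C(C)C | intermediate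
17 | 2-{(1S)-1-[3,4-bis(methoxymethoxy)-2-(3-methylbut-2-en-1-yl)phenyl]-3-chloropropoxy}-1,3,2-benzodioxaborole | ClCC[C@H](OB1Oc2ccccc2O1)c1ccc(OCOC)c(OCOC)c1CC=C(C)C | intermediate
18 | (1S)-1-[3,4-bis(methoxymethoxy)-2-(3-methylbut-2-en-1-yl)phenyl]-3-chloropropan-1-ol | O[C@H](c1ccc(OCOC)c(OCOC)c1CC=C(C)C)CCCl | intermediate
19 | (1S)-1-[3,4-bis(methoxymethoxy)-2-(3-methylbut-2-en-1-yl)phenyl]-3-iodopropan-1-ol | O[C@H](c1ccc(OCOC)c(OCOC)c1CC=C(C)C)CCI | intermediate
20 | {2-[(3S)-3-[3,4-bis(methoxymethoxy)-2-(3-methylbut-2-en-1-yl)phenyl]-3-hydroxypropyl]-4-methoxy-5-(methoxymethoxy)-6-(3-methylbut-2-en-1-yl)phenyl}palladium iodide (divalent palladium, phosphine ligand omitted) | COc1cc(CC[C@H](O)c2ccc(OCOC)c(OCOC)c2CC=C(C)C)c([Pd]I)c(CC=C(C)C)c1OCOC | intermediate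
21 | (2S)-2-[3,4-bis(methoxymethoxy)-2-(3-methylbut-2-en-1-yl)phenyl]-6-methoxy-7-(methoxymethoxy)-8-(3-methylbut-2-en-1-yl)-3,4-dihydro-2H-chromene | COc1cc2c(c(CC=C(C)C)c1OCOC)O[C@H](c1ccc(OCOC)c(OCOC)c1CC=C(C)C)CC2 | intermediate
22 | (2S)-2-[3,4-dihydroxy-2-(3-methylbut-2-en-1-yl)phenyl]-6-methoxy-8-(3-methylbut-2-en-1-yl)-3,4-dihydro-2H-chromen-7-ol | COc1cc2c(c(CC=C(C)C)c1O)O[C@H](c1ccc(O)c(O)c1CC=C(C)C)CC2 | target

Total step count: 10 (steps 1–3 ring A, steps 4–8 ring B, steps 9–10 union and deprotection).
Longest linear sequence: 7 steps (4, 5, 6, 7, 8, 9, 10).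

**Steps most likely to fail**

1. Step 9 (Proposed new method). What may go wrong:
- β-hydride elimination from the palladium alkoxide may outrun C–O reductive elimination, which would reduce the arene, oxidise the carbinol and lose the stereocentre.
- The base may close 19 to an oxetane before it alkylates the palladacycle.
- Palladium may migrate into the neighbouring prenyl group.

Fallback (known chemistry only; sets out from 6 and 12, returns at 21): ring C is closed instead at O1–C2 by a Mitsunobu reaction with inversion. Bromide 6 is taken through bromine–lithium exchange (n-BuLi, THF, −78 °C), borylation with B(OMe)3 and oxidation (H2O2, NaOH) to 4-methoxy-3-(methoxymethoxy)-2-(3-methylbut-2-en-1-yl)phenol F1. Magnesium-mediated ortho-formylation (MgCl2, Et3N, paraformaldehyde, MeCN, reflux) should convert F1 at its only free ortho position into 2-hydroxy-5-methoxy-4-(methoxymethoxy)-3-(3-methylbut-2-en-1-yl)benzaldehyde F2. Bromide 12 is lithiated in the same way and acylated with N-methoxy-N-methylacetamide to 1-[3,4-bis(methoxymethoxy)-2-(3-methylbut-2-en-1-yl)phenyl]ethan-1-one F3. Claisen–Schmidt condensation of F2 and F3 (KOH, EtOH) should give (2E)-1-[3,4-bis(methoxymethoxy)-2-(3-methylbut-2-en-1-yl)phenyl]-3-[2-hydroxy-5-methoxy-4-(methoxymethoxy)-3-(3-methylbut-2-en-1-yl)phenyl]prop-2-en-1-one F4. Hydrogenation of the enone C=C with RhCl(PPh3)3 and H2, which spares the trisubstituted prenyl olefins, should give 1-[3,4-bis(methoxymethoxy)-2-(3-methylbut-2-en-1-yl)phenyl]-3-[2-hydroxy-5-methoxy-4-(methoxymethoxy)-3-(3-methylbut-2-en-1-yl)phenyl]propan-1-one F5. CBS reduction with the (S)-oxazaborolidine and excess catecholborane should give 2-[(3R)-3-[3,4-bis(methoxymethoxy)-2-(3-methylbut-2-en-1-yl)phenyl]-3-hydroxypropyl]-4-methoxy-5-(methoxymethoxy)-6-(3-methylbut-2-en-1-yl)phenol F6. Mitsunobu cyclisation (PPh3, DIAD, THF, 0 °C) with inversion at the carbinol carbon should then give 21.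

2. Step 2. What may go wrong:
- The ortho-bromoaryllithium may lose LiBr to an aryne before it is transferred to copper.
- The allyl system may couple at its tertiary end (SN2′), giving the reverse-prenyl isomer.

Fallback (sets out from 1, returns at 6): the prenyl group is delivered through oxygen by a Claisen rearrangement instead of through an aryl anion. Phenol 1 is O-alkylated at the tertiary allyl terminus with tert-butyl 2-methylbut-3-en-2-yl carbonate and Pd(PPh3)4 (THF, 0 °C, Tsuji–Trost reaction) to 4-bromo-1-methoxy-2-[(2-methylbut-3-en-2-yl)oxy]benzene F7. Heating (N,N-diethylaniline, about 140 °C) should trigger the aromatic Claisen rearrangement into the only free ortho position and give 3-bromo-6-methoxy-2-(3-methylbut-2-en-1-yl)phenol F8. MOMCl and K2CO3 in acetone then give 6.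

3. Step 10. What may go wrong:
- Acid may cyclise a prenyl group onto its neighbouring free phenol.
- Acid may ionise the benzylic C2–O1 bond, which the para-oxygenated ring B assists, and erode the configuration at C2.

Fallback (sets out from 21, returns at 22): the acetals are exchanged for silyl ethers under buffered, non-protic conditions and the phenols are then freed by fluoride. Et3SiOTf and 2,2'-bipyridyl (CH2Cl2, 0 °C) should convert 21 into (2S)-2-{3,4-bis[(triethylsilyl)oxy]-2-(3-methylbut-2-en-1-yl)phenyl}-6-methoxy-8-(3-methylbut-2-en-1-yl)-7-[(triethylsilyl)oxy]-3,4-dihydro-2H-chromene F9. Bu4NF buffered with AcOH (THF, 0 °C) should then give 22.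

Further compounds
F1 | step 9 | 4-methoxy-3-(methoxymethoxy)-2-(3-methylbut-2-en-1-yl)phenol | COc1ccc(O)c(CC=C(C)C)c1OCOC
F2 | step 9 | 2-hydroxy-5-methoxy-4-(methoxymethoxy)-3-(3-methylbut-2-en-1-yl)benzaldehyde | COc1cc(C=O)c(O)c(CC=C(C)C)c1OCOC
F3 | step 9 | 1-[3,4-bis(methoxymethoxy)-2-(3-methylbut-2-en-1-yl)phenyl]ethan-1-one | CC(=O)c1ccc(OCOC)c(OCOC)c1CC=C(C)C
F4 | step 9 | (2E)-1-[3,4-bis(methoxymethoxy)-2-(3-methylbut-2-en-1-yl)phenyl]-3-[2-hydroxy-5-methoxy-4-(methoxymethoxy)-3-(3-methylbut-2-en-1-yl)phenyl]prop-2-en-1-one | COc1cc(/C=C/C(=O)c2ccc(OCOC)c(OCOC)c2CC=C(C)C)c(O)c(CC=C(C)C)c1OCOC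
F5 | step 9 | 1-[3,4-bis(methoxymethoxy)-2-(3-methylbut-2-en-1-yl)phenyl]-3-[2-hydroxy-5-methoxy-4-(methoxymethoxy)-3-(3-methylbut-2-en-1-yl)phenyl]propan-1-one | COc1cc(CCC(=O)c2ccc(OCOC)c(OCOC)c2CC=C(C)C)c(O)c(CC=C(C)C)c1OCOC
F6 | step 9 | 2-[(3R)-3-[3,4-bis(methoxymethoxy)-2-(3-methylbut-2-en-1-yl)phenyl]-3-hydroxypropyl]-4-methoxy-5-(methoxymethoxy)-6-(3-methylbut-2-en-1-yl)phenol | COc1cc(CC[C@@H](O)c2ccc(OCOC)c(OCOC)c2CC=C(C)C)c(O)c(CC=C(C)C)c1OCOC
F7 | step 2 | 4-bromo-1-methoxy-2-[(2-methylbut-3-en-2-yl)oxy]benzene | COc1ccc(Br)cc1OC(C)(C)C=C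
F8 | step 2 | 3-bromo-6-methoxy-2-(3-methylbut-2-en-1-yl)phenol | COc1ccc(Br)c(CC=C(C)C)c1O
F9 | step 10 | (2S)-2-{3,4-bis[(triethylsilyl)oxy]-2-(3-methylbut-2-en-1-yl)phenyl}-6-methoxy-8-(3-methylbut-2-en-1-yl)-7-[(triethylsilyl)oxy]-3,4-dihydro-2H-chromene | COc1cc2c(c(CC=C(C)C)c1O[Si](CC)(CC)CC)O[C@H](c1ccc(O[Si](CC)(CC)CC)c(O[Si](CC)(CC)CC)c1CC=C(C)C)CC2
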